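The data stem from a simulated flask on assumed constants.

A leftover starts the reckoning: at 2.50 min Saturday's flask shows 59% target and 0% isomer of the product A, so 41.0% of the charge sits in neither.

| flask | solid substrate | remark | time |
|---|---|---|---|
| Saturday's | 0.20 mM | the very flask that is asked about, followed so far |  |
| Wednesday's | 0.13 mM | run made earlier |  |
| flask | 0.20 mM |  | 10 min |

| run | time / min | isomer of the product A / % | target / % |
|---|---|---|---|
| Saturday's | 0.500 | 0 | 34 |
| Saturday's | 1.00 | 0 | 59 |
| Saturday's | 1.50 | 0 | 57 |
| Saturday's | 2.50 | 0 | 59 |
| Saturday's | 3.00 | 1 | 56 |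
| Saturday's | 4.00 | 3 | 58 |
| Wednesday's | 0.200 | 1 | 18 |
| Wednesday's | 0.667 | 0 | 60 |
| Wednesday's | 1.00 | 0 | 62 |
| Wednesday's | 1.50 | 0 | 62 |
| Wednesday's | 2.50 | 0 | 62 |
| Wednesday's | 3.00 | 3 | 62 |
| Wednesday's | 4.00 | 1 | 64 |

(each reading ± 1.5 percentage points)

- share of isomer of the product A in isomer of the product A plus target at 5.0 s
- share of isomer of the product A in isomer of the product A plus target at 10 min
- which of isomer of the product A and target there is more of at 10 min

- solid substrate is a solid; its amount is given per volume of the solution
- at the start none of the solid substrate is in solution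

The rise of target stops early, and the stop follows the charge: Wednesday's flask, with 0.13 mM, is flat by 0.667 min, and Saturday's, with 0.20 mM, by 1.00 min. These times stand in a ratio of 1.50 and the charges in a ratio of 1.54, which looks like a steady feed from the solid. Time per charge, times the charge, over the asked time gives 0.100, the feed fraction: the part of the run during which material still arrives. It lies below one, so unless target itself feeds the isomer, the share at 10 min is the plateau share. Saturday's readings from 1.00 min on average 0.800% isomer and 57.8% target, so my reckoning is a share near 1.37%, with target ahead. Is one number enough? Saturday's last isomer reading of 3% stands against a scatter of 1.5 percentage points, but Wednesday's goes from 3% to 1% over the same times, so I commit to no drift.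

The forecast gives 0.5% at 5.0 s, 12% at 10 min and target ahead, expecting “a slow follow-on step with a lag”.

The flask gives 0.229% at 5.0 s and 0.369% at 10 min, with target ahead, 57.6% against 0.213%.

    third conformer → third product (k = 0.0657 s⁻¹)
    starting material ⇌ other conformer (K = 0.0130, k = 0.0582 s⁻¹)
    starting material + target → side product (k = 145 M⁻¹ s⁻¹)
    starting material → target (k = 0.0878 s⁻¹)
    other conformer → isomer of the product A (k = 0.0162 s⁻¹)
    solid substrate ⇌ starting material, rate k6*(cs6 - [starting material]) while solid is left; crystals form when [starting material] > cs6 (solubility = 0.0640 mM, k = 0.156 s⁻¹)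
    other conformer ⇌ third conformer (K = 0.410, k = 0.0643 s⁻¹)
    target ⇌ isomer of the product B (K = 0.383, k = 0.0234 s⁻¹)

Solid substrate, solid and dissolved, falls under 2.00% of its charge at 1.13 min, far earlier than 10 min: a fraction of 0.113 beside the feed fraction 0.100. From 1.00 min to 10.0 min isomer of the product A moves from 0.204% to 0.213%. For the flask with 0.80 mM the feed fraction scales to 0.400, still below one, and that flask ends with 0% of its charge left and a share of 0.467%.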